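The target is cut at the Z‑alkene that links C8 of ring A to the tertiary carbinol carbon. The C7 phenol oxygen and the carbinol oxygen sit on the same side of that alkene, so one diisopropylsilicon atom can bridge them. Ring‑closing metathesis of the two vinyl groups then forms the only C–C bond between the two enantiopure halves, as the endocyclic double bond of an eight‑membered 1,3‑dioxa‑2‑silacyclooctene fused to ring A, which can only be Z. The precursor is a silaketal diene made from (S)‑7‑hydroxy‑8‑vinylflavanone and (R)‑2‑hydroxy‑2‑methylbut‑3‑enyl acetate; buffered fluoride then releases the target.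

Key step: step 10

Assumption: the ligand enantiomers named in steps 4 and 7 are those expected by analogy to give the 2S and the R centre; if the optical rotation of 7 or 13 shows the opposite sense, the mirror‑image ligand is used with nothing else changed.

Step 1
Reactants: 1 2,4‑dihydroxyacetophenone
Product: 2 2,4‑dihydroxy‑3‑iodoacetophenone
Conditions: I2, HIO3, EtOH–H2O, 35 °C
Reagents that add atoms: iodine, II; iodic acid, OI(=O)=O
Why: Electrophilic aromatic iodination, in which the carbon between the two hydroxyls is activated by both and the chelated 2‑hydroxyl/acetyl pair directs attack to C3 over C5, while iodic acid reoxidises iodide so that all iodine is used.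

Step 2
Reactants: 2 2,4‑dihydroxy‑3‑iodoacetophenone
Product: 3 2‑hydroxy‑3‑iodo‑4‑(methoxymethoxy)acetophenone
Conditions: MOMCl, K2CO3, acetone, 0 °C to rt
Reagents that add atoms: chloromethyl methyl ether, COCCl
Why: Williamson‑type O‑alkylation that should touch only the 4‑hydroxyl, because the 2‑hydroxyl is locked in a hydrogen bond to the ketone and flanked by iodine and the acyl group.

Step 3
Reactants: 3 2‑hydroxy‑3‑iodo‑4‑(methoxymethoxy)acetophenone
Product: 5 8‑iodo‑7‑(methoxymethoxy)chromone, via enaminone 4 (not isolated)
Conditions: DMF‑DMA, toluene, 95 °C; evaporate; then AcOH, CH2Cl2, 40 °C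
Reagents that add atoms: N,N‑dimethylformamide dimethyl acetal, COC(OC)N(C)C
Why: Condensation of the methyl ketone with the formamide acetal supplies C2 as an enaminone, and weak acid then promotes intramolecular oxa‑Michael addition of the phenol with loss of dimethylamine (enaminone route to chromones) without cleaving the aryl acetal.

Step 4
Reactants: 5 8‑iodo‑7‑(methoxymethoxy)chromone; 6 phenylboronic acid
Product: 7 (S)‑8‑iodo‑7‑(methoxymethoxy)flavanone
Conditions: Pd(OCOCF3)2 (5 mol%), (R)‑t‑BuPyOx (6 mol%), NH4PF6, H2O, ClCH2CH2Cl, 60 °C
Reagents that add atoms: none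
Why: Catalytic asymmetric 1,4‑arylation in which a phenylpalladium species formed by transmetalation from boron inserts the C2=C3 bond and the palladium enolate is protonated by water; the tert‑butyl group of the pyridine‑oxazoline ligand shields one face of the bound chromone so that phenyl reaches the face of C2 that gives S, and the cycle stays at divalent palladium, so the C–I bond should be left alone.

Step 5
Reactants: 7 (S)‑8‑iodo‑7‑(methoxymethoxy)flavanone; 8 tributyl(vinyl)stannane
Product: 9 (S)‑7‑(methoxymethoxy)‑8‑vinylflavanone
Conditions: Pd(PPh3)4 (5 mol%), toluene, 100 °C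
Reagents that add atoms: none
Why: Stille coupling (oxidative addition of zerovalent palladium into C8–I, vinyl transfer from tin, reductive elimination) runs without base, so the C2 centre, which would racemise by retro‑oxa‑Michael opening under base, and the acetal are not at risk.

Step 6
Reactants: 9 (S)‑7‑(methoxymethoxy)‑8‑vinylflavanone
Product: 10 (S)‑7‑hydroxy‑8‑vinylflavanone
Conditions: 2 M HCl in MeOH, THF, 40 °C
Reagents that add atoms: none
Why: Acid‑catalysed transacetalisation of the aryl methoxymethyl ether to methanol frees the phenol, while the C8 vinyl group, on a ring whose two oxygens are conjugated to the C4 ketone, is slow to protonate and the flavanone ring does not open under mild acid.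

Step 7
Reactants: 11 racemic 2‑methyl‑2‑vinyloxirane
Product: 13 (R)‑2‑methylbut‑3‑ene‑1,2‑diol, via cyclic carbonate 12 (not isolated)
Conditions: Pd2(dba)3·CHCl3 (1 mol%), (S,S)‑DACH‑phenyl Trost ligand (3 mol%), Et3B (1 mol%), NaHCO3, CH2Cl2–H2O, rt; then NaOH aq., rt
Reagents that add atoms: sodium hydrogen carbonate, [Na+].OC([O-])=O
Why: Dynamic kinetic asymmetric allylic substitution (Tsuji–Trost type), in which zerovalent palladium ionises both enantiomers of the epoxide to π‑allyl complexes that interconvert faster than they are captured, the chiral ligand pocket with boron‑templated delivery of the carbonate oxygen to the tertiary terminus sets the R centre, and hydroxide then opens the cyclic carbonate.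

Step 8
Reactants: 13 (R)‑2‑methylbut‑3‑ene‑1,2‑diol
Product: 14 (R)‑2‑hydroxy‑2‑methylbut‑3‑enyl acetate
Conditions: Ac2O (1.05 equiv), pyridine, CH2Cl2, 0 °C
Reagents that add atoms: acetic anhydride, CC(=O)OC(C)=O
Why: Acylation of the unhindered primary hydroxyl is far faster than that of the tertiary allylic hydroxyl in the absence of an acyl‑transfer catalyst, and the stereocentre takes no part.

Step 9
Reactants: 14 (R)‑2‑hydroxy‑2‑methylbut‑3‑enyl acetate; 10 (S)‑7‑hydroxy‑8‑vinylflavanone
Product: 16 mixed diisopropylsilaketal diene, via silyl triflate 15 (not isolated)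
Conditions: iPr2Si(OTf)2 (1.05 equiv), 2,6‑lutidine, CH2Cl2, −78 to 0 °C, 14 added first; then 10, imidazole, 0 °C to rt
Reagents that add atoms: diisopropylsilyl bis(trifluoromethanesulfonate), CC(C)[Si](OS(=O)(=O)C(F)(F)F)(OS(=O)(=O)C(F)(F)F)C(C)C
Why: Two successive substitutions at silicon (mixed silaketal formation), in which the tertiary alcohol displaces one triflate and its bulk blocks a second addition of 14, after which the remaining silyl triflate is captured by the more acidic phenol, both stereocentres being spectators.

Step 10
Reactants: 16 mixed diisopropylsilaketal diene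
Product: 17 benzo‑fused eight‑membered cyclic silaketal with endocyclic Z‑alkene
Conditions: second‑generation Hoveyda–Grubbs catalyst RuCl2(H2IMes)(=CH‑C6H4‑2‑OiPr) (10 mol%, in portions), toluene (0.005 M), 80 °C, argon sparge
Reagents that add atoms: none
Why: The ruthenium alkylidene exchanges onto the less hindered aryl vinyl group, the resulting benzylidene undergoes [2+2] cycloaddition with the vinyl group on the quaternary carbinol carbon, and cycloreversion of the ruthenacyclobutane releases the ring alkene while the chain is carried on with loss of ethylene. The closest known reaction type is temporary silicon‑tethered ring‑closing metathesis of bis(alkenyloxy)silanes to medium‑ring cyclic silaketals. The one ring closed is the eight‑membered 1,3‑dioxa‑2‑silacyclooct‑5‑ene fused to ring A at C7–C8, made by joining the two internal alkene carbons so that the new double bond is endocyclic. No stereocentre is created; the geometry is dictated by the ring, because an eight‑membered ring that already holds the planar arene bond cannot accommodate an E double bond. The step needs Z geometry and closure in preference to oligomerisation, and the substrate secures both through the ring constraint, the long Si–O bonds, the two isopropyl groups on silicon and the quaternary carbinol carbon, which fold the chain, helped by high dilution and removal of ethylene. The tether also masks the phenol and the tertiary allylic alcohol, which could otherwise bind ruthenium or ionise towards a 2H‑chromene.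

Step 11
Reactants: 17 benzo‑fused eight‑membered cyclic silaketal with endocyclic Z‑alkene
Product: 18 target, (2R,3Z)‑2‑hydroxy‑4‑[(2S)‑7‑hydroxy‑4‑oxo‑2‑phenylchroman‑8‑yl]‑2‑methylbut‑3‑enyl acetate
Conditions: HF·pyridine, pyridine, THF, 0 °C to rt; NaHCO3 quench
Reagents that add atoms: none
Why: Fluoride‑driven cleavage of both Si–O bonds (desilylation), with pyridine‑buffered HF being neither acidic enough to ionise the tertiary allylic alcohol towards a chromene nor basic enough to open the flavanone ring or move the acetate, so the alkene geometry and both stereocentres are kept.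

**Compound list**

1 | 2,4‑dihydroxyacetophenone | CC(=O)c1ccc(O)cc1O | starting material
2 | 2,4‑dihydroxy‑3‑iodoacetophenone | CC(=O)c1ccc(O)c(I)c1O | intermediate
3 | 2‑hydroxy‑3‑iodo‑4‑(methoxymethoxy)acetophenone | CC(=O)c1ccc(OCOC)c(I)c1O | intermediate
4 | (E)‑3‑(dimethylamino)‑1‑[2‑hydroxy‑3‑iodo‑4‑(methoxymethoxy)phenyl]prop‑2‑en‑1‑one (enaminone, formed in the flask) | CN(C)/C=C/C(=O)c1ccc(OCOC)c(I)c1O | intermediate
5 | 8‑iodo‑7‑(methoxymethoxy)chromone | O=c1ccoc2c(I)c(OCOC)ccc12 | intermediate
6 | phenylboronic acid | OB(O)c1ccccc1 | starting material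
7 | (S)‑8‑iodo‑7‑(methoxymethoxy)flavanone | COCOc1ccc2c(c1I)O[C@H](c1ccccc1)CC2=O | intermediate
8 | tributyl(vinyl)stannane | C=C[Sn](CCCC)(CCCC)CCCC | starting material
9 | (S)‑7‑(methoxymethoxy)‑8‑vinylflavanone | COCOc1ccc2c(c1C=C)O[C@H](c1ccccc1)CC2=O | intermediate
10 | (S)‑7‑hydroxy‑8‑vinylflavanone | C=Cc1c(O)ccc2c1O[C@H](c1ccccc1)CC2=O | intermediate
11 | racemic 2‑methyl‑2‑vinyloxirane (isoprene monoepoxide) | CC1(C=C)CO1 | starting material
12 | (R)‑4‑methyl‑4‑vinyl‑1,3‑dioxolan‑2‑one (cyclic carbonate, formed in the flask) | O=C1OC[C@@](C)(C=C)O1 | intermediate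
13 | (R)‑2‑methylbut‑3‑ene‑1,2‑diol | OC[C@](C)(O)C=C | intermediate
14 | (R)‑2‑hydroxy‑2‑methylbut‑3‑enyl acetate | CC(=O)OC[C@](C)(O)C=C | intermediate
15 | (R)‑2‑{[diisopropyl(trifluoromethanesulfonyloxy)silyl]oxy}‑2‑methylbut‑3‑enyl acetate (silyl triflate, formed in the flask) | CC(=O)OC[C@@](C)(C=C)O[Si](C(C)C)(C(C)C)OS(=O)(=O)C(F)(F)F | intermediate
16 | (R)‑2‑{[diisopropyl({(S)‑4‑oxo‑2‑phenyl‑8‑vinylchroman‑7‑yl}oxy)silyl]oxy}‑2‑methylbut‑3‑enyl acetate (mixed silaketal diene) | CC(=O)OC[C@@](C)(C=C)O[Si](C(C)C)(C(C)C)Oc1ccc2c(c1C=C)O[C@H](c1ccccc1)CC2=O | intermediate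
17 | cyclic diisopropylsilaketal: eight‑membered 1,3‑dioxa‑2‑silacyclooct‑5‑ene fused to ring A at C7–C8, Z ring alkene, R carbinol carbon bearing methyl and acetoxymethyl, S at flavanone C2 | CC(=O)OC[C@]1(C)O[Si](C(C)C)(C(C)C)Oc2ccc3c(c2/C=C\1)O[C@H](c2ccccc2)CC3=O | intermediate
18 | (2R,3Z)‑2‑hydroxy‑4‑[(2S)‑7‑hydroxy‑4‑oxo‑2‑phenylchroman‑8‑yl]‑2‑methylbut‑3‑enyl acetate (CNP0372308.1) | CC(=O)OC[C@](C)(O)/C=C\c1c(O)ccc2c1O[C@H](c1ccccc1)CC2=O | target

**Step count and risks**

Total step count: 11. Longest linear sequence: 9 steps (steps 1–6, then 9–11); the side‑chain branch contributes steps 7 and 8.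

Steps most likely to fail:

1. Step 10. The carbene may engage the vinyl group on the quaternary carbon too slowly, so that catalyst decay, chelation of the benzylidene by the flanking ring oxygen, or intermolecular dimerisation outruns closure of the eight‑membered ring. The fallback sets out from 10 and 14 and returns at 18. Cross‑metathesis of 10 with an excess of 14 (second‑generation Hoveyda–Grubbs catalyst, CH2Cl2, 40 °C) should give the E isomer of the target F1. Irradiation of F1 with blue light and Ir(ppy)3 in MeCN at rt should then move the alkene to Z by triplet energy transfer, since the Z isomer is twisted out of conjugation by the two ortho oxygens, accepts energy poorly and accumulates. This gives 18 without any silicon chemistry.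

2. Step 4. Adventitious reduction of the catalyst to zerovalent palladium could lead to oxidative addition into the C8–I bond (biaryl formation or loss of iodine), or the iodine next to the ring oxygen could erode facial selectivity. The fallback sets out from 5 and returns at 9. Stille coupling of 5 with 8 (Pd(PPh3)4, toluene, 100 °C) first gives 7‑(methoxymethoxy)‑8‑vinylchromone F2, so that no halide remains. Rhodium‑catalysed asymmetric 1,4‑addition of 6 to F2 ([Rh(OH)(cod)]2 with an electron‑poor chiral MeO‑BIPHEP‑type diphosphine, toluene–H2O, rt) then sets C2, the arylrhodium species preferring the enone to the hindered aryl alkene, and delivers 9.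

3. Step 9. The second Si–O bond may form incompletely at the hindered silyl triflate, symmetrical silaketals may arise by exchange, or the aryl silyl ether may hydrolyse during isolation. The fallback sets out from 14 and returns at 16. Silylation of 14 with chlorodiisopropylsilane (imidazole, CH2Cl2, 0 °C) gives the isolable hydrosilyl ether F3, which can be purified and dosed exactly. N‑Bromosuccinimide in CH2Cl2 at 0 °C converts its Si–H bond into Si–Br to give the bromosilyl ether F4 in the flask, and addition of 10 with Et3N and a little DMAP then forms 16, which is carried on after filtration through base‑washed silica.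

Further compounds
F1 | step 10 | (2R,3E)‑2‑hydroxy‑4‑[(2S)‑7‑hydroxy‑4‑oxo‑2‑phenylchroman‑8‑yl]‑2‑methylbut‑3‑enyl acetate (E isomer of the target) | CC(=O)OC[C@](C)(O)/C=C/c1c(O)ccc2c1O[C@H](c1ccccc1)CC2=O
F2 | step 4 | 7‑(methoxymethoxy)‑8‑vinylchromone | O=c1ccoc2c(C=C)c(OCOC)ccc12
F3 | step 9 | (R)‑2‑[(diisopropylsilyl)oxy]‑2‑methylbut‑3‑enyl acetate | CC(=O)OC[C@@](C)(C=C)O[SiH](C(C)C)C(C)C
F4 | step 9 | (R)‑2‑{[bromo(diisopropyl)silyl]oxy}‑2‑methylbut‑3‑enyl acetate | CC(=O)OC[C@@](C)(C=C)O[Si](Br)(C(C)C)C(C)C
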